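One millimolar of coupling partner is the coin I count in, and the question for each flask is how much of it ends up as target.

| setting | dusk | midnight | summer | noon | winter |
|---|---|---|---|---|---|
| starting material | 150 mM | 75.0 mM | 150 mM | 300 mM | 520 mM |
| coupling partner | 165 mM | 90.0 mM | 165 mM | 165 mM | 165 mM |
| free catalyst | 3.00 mM | 3.00 mM | 3.00 mM | 3.00 mM | 3.00 mM |
| target |  |  | 75.0 mM |  |  |
| time |  |  |  |  | 17 min |

| run | time / min | [target] / mM |
|---|---|---|
| dusk run | 0.76 | 12.5 |
| dusk run | 2.3 | 30.3 |
| dusk run | 4.4 | 45.8 |
| dusk run | 6.9 | 54.6 |
| dusk run | 9.9 | 60.3 |
| dusk run | 13 | 61.8 |
| dusk run | 17 | 64.9 |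
| midnight run | 0.76 | 6.1 |
| midnight run | 2.3 | 15.7 |
| midnight run | 4.4 | 23.5 |
| midnight run | 6.9 | 28.6 |
| midnight run | 9.9 | 34.3 |
| midnight run | 13 | 36.4 |
| midnight run | 17 | 38.5 |
| summer run | 0.76 | 87.7 |
| summer run | 2.3 | 105.4 |
| summer run | 4.4 | 120.1 |
| summer run | 6.9 | 129.2 |
| summer run | 9.9 | 135.2 |
| summer run | 13 | 137.5 |
| summer run | 17 | 139.3 |
| noon run | 0.76 | 20.2 |
| noon run | 2.3 | 46.6 |
| noon run | 4.4 | 64.5 |
| noon run | 6.9 | 72.6 |
| noon run | 9.9 | 77.5 |
| noon run | 13 | 78.2 |
| noon run | 17 | 79.8 |

(each reading ± 0.4 mM)

1. the exponent of [starting material] in the starting rate at the charge of the dusk run (at the point where two percent of the starting material have become target) (one fixed amount of target, the same in the runs compared)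
2. the exponent of [coupling partner] in the starting rate at the charge of the dusk run (at the point where two percent of the starting material have become target)
3. target in the winter run at 17 min, as a share of the starting material charged

- Overall: starting material + coupling partner -> target, with free catalyst as catalyst.
- Constant volume, constant temperature.
- Bound and free are read together.
- An order is taken over about fifteen percent of the charge, up and down.

I follow the dusk run in slow motion. In the first instants, target reaches 12.5 mM at 0.76 min, a mean rate of 16.4 mM/min. The noon run, with 2.00 times the starting material, manages 26.6 mM/min over the same interval, so extra starting material helps, but less than in proportion. In the middle of the dusk run, between 4.4 min and 6.9 min, the mean rate reads 3.52 mM/min. At the end of the dusk run, between 13 min and 17 min, it reads 0.775 mM/min. Yet by subtraction 85.1 mM of the 150 mM of starting material in the dusk run remains at the last reading. The summer run gains 64.3 mM on its 75.0 mM of added target, against 64.9 mM made in the dusk run.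

In the dusk run, 64.9 mM of target on 165 mM of coupling partner makes 39.3 %. I carry this as the partner yield, φ: target at the last reading as a share of the coupling partner charged. I count on the partner because in the noon run it is the limiting reagent, with less of it charged than of starting material. There φ is 48.4 %, and in the midnight run it is 42.8 %.

From the dusk run to the noon run, at one partner charge of 165 mM and one catalyst charge of 3.00 mM, doubling the starting material goes with a rise in φ of 9 percentage points. I continue that step on the logarithm of the charge up to the winter run. This gives φ = 55.5 %, or 91.6 mM of target, which is 17.6 % of the starting material charged.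

The forecast gives 15 %, within 13 % to 17.5 %, so my figure stands just higher than its high end. For the orders it gives 0.8 in starting material and 0.2 in coupling partner, and it reads the slowing thus: “the catalyst is dying, and it dies faster at higher starting material”.

The simulation gives orders of 0.83 and 0.32, and 16.9 % for the winter run.

    free catalyst + starting material ⇌ catalyst-substrate complex (62.40 /M/min, 4.710 /min)
    catalyst-substrate complex + coupling partner → target + free catalyst (197.4 /M/min)
    catalyst-substrate complex → spent catalyst + starting material (0.2370 /min)
    2 coupling partner → lost reagent (1.578 /M/min)

As a partner yield, the winter result is φ = 53.3 %, against my 55.5 %. By the step to lost reagent alone, the first half-life of the coupling partner at the winter charge is 1.92 min. In the midnight run, that step's first half-life on 90.0 mM is 3.52 min, and φ stands at 42.8 %, higher than the 39.3 % of the dusk run, with half the starting material.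

The earlier runs and the new flask were computed for substances that don't exist, and the scatter is random.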